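**Retrosynthetic overview**
- Feature: glycerol C2 is the only stereocentre, and it is stereogenic only because O1 carries acetyl and O3 carries hydrogen. Without the acetyl group the molecule is an achiral 2-acyl-propane-1,3-diol with two enantiotopic CH2OH arms.
- Last bond made: O1–C(O)CH3, by lipase-mediated acetyl transfer from vinyl acetate to the pro-S CH2OH of diol 9, which creates the (S) centre at C2.
- Before that: the O2–acyl ester bond is made on cis-1,3-O-benzylideneglycerol 6 (Steglich), and the acetal is then cleaved with B(OH)3 under non-migrating conditions.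
- Acid part: the C2=C3 bond of the enoate comes from a Horner–Wadsworth–Emmons olefination of dihydro-β-ionone 1, followed by saponification to acid 5.
- Rings: none is formed. The trimethylcyclohexene ring is bought with 1, and the 1,3-dioxane ring of 6 is only a temporary protecting ring.

Key step: step 5

Assumption: immobilised Burkholderia cepacia lipase is taken to acetylate the pro-S hydroxymethyl arm of 9, by analogy with 2-O-substituted glycerols. Sense and level are to be checked on the first run by chiral HPLC and MTPA-ester analysis.

**Step 1**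
Reactants: 1 dihydro-β-ionone [4-(2,6,6-trimethylcyclohex-1-en-1-yl)butan-2-one]; 2 triethyl phosphonoacetate
Product: 4 ethyl (2E)-3-methyl-5-(2,6,6-trimethylcyclohex-1-en-1-yl)pent-2-enoate, via sodium triethyl phosphonoacetate 3 (not isolated)
Conditions: NaH (1.3 equiv), 2, THF, 0 °C; then 1, 0 °C → reflux; aq. NH4Cl; SiO2 chromatography (AgNO3-impregnated if needed) to remove the (2Z)-isomer
Reagents that add atoms: none
Why: Horner–Wadsworth–Emmons olefination of a methyl ketone by the stabilised phosphonate carbanion should give an (E)-rich mixture of the trisubstituted enoates, because the longer chain prefers to lie trans to the ester, and the (2E)-ester is then separated by chromatography.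

**Step 2**
Reactants: 4 ethyl (2E)-3-methyl-5-(2,6,6-trimethylcyclohex-1-en-1-yl)pent-2-enoate
Product: 5 (2E)-3-methyl-5-(2,6,6-trimethylcyclohex-1-en-1-yl)pent-2-enoic acid
Conditions: NaOH (3 equiv), EtOH/H2O, 60 °C; then 1 M HCl to pH 3, 0 °C
Reagents that add atoms: sodium hydroxide, [Na+].[OH-]
Why: Saponification by acyl–oxygen cleavage gives a carboxylate that hydroxide does not deprotonate further, so the (2E) geometry and the conjugation should be kept, and brief cold dilute acid should leave the tetrasubstituted ring alkene untouched.

**Step 3**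
Reactants: 5 (2E)-3-methyl-5-(2,6,6-trimethylcyclohex-1-en-1-yl)pent-2-enoic acid; 6 cis-2-phenyl-1,3-dioxan-5-ol (cis-1,3-O-benzylideneglycerol)
Product: 7 cis-2-phenyl-1,3-dioxan-5-yl (2E)-3-methyl-5-(2,6,6-trimethylcyclohex-1-en-1-yl)pent-2-enoate
Conditions: DCC (1.2 equiv), DMAP (0.1 equiv), CH2Cl2, 0 °C → rt; filter
Reagents that add atoms: none
Why: Steglich esterification is the standard way to acylate O2 of 1,3-O-benzylideneglycerol, since the N-acylpyridinium ion formed with DMAP acylates the secondary alcohol without a base strong enough to deconjugate or isomerise the enoate.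

**Step 4**
Reactants: 7 cis-2-phenyl-1,3-dioxan-5-yl (2E)-3-methyl-5-(2,6,6-trimethylcyclohex-1-en-1-yl)pent-2-enoate
Product: 9 1,3-dihydroxypropan-2-yl (2E)-3-methyl-5-(2,6,6-trimethylcyclohex-1-en-1-yl)pent-2-enoate, via cyclic borate ester 8 (not isolated)
Conditions: B(OH)3 (5 equiv), B(OMe)3, sealed tube, 100 °C; concentrate; then Et2O/H2O, 0 °C; use crude at once (or quick flash on B(OH)3-impregnated SiO2)
Reagents that add atoms: none
Why: Boric-acid-mediated transacetalisation of the benzylidene acetal is a known route to 2-monoacylglycerols, because O1 and O3 are held in a 1,3,2-dioxaborinane as they are released, so the acyl group should not migrate from O2 before the borate is hydrolysed in cold water.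

**Step 5**
Reactants: 9 1,3-dihydroxypropan-2-yl (2E)-3-methyl-5-(2,6,6-trimethylcyclohex-1-en-1-yl)pent-2-enoate; 10 vinyl acetate
Product: 11 (2S)-1-(acetyloxy)-3-hydroxypropan-2-yl (2E)-3-methyl-5-(2,6,6-trimethylcyclohex-1-en-1-yl)pent-2-enoate (target; a 1-O-acetyl-2-O-acyl-sn-glycerol)
Conditions: immobilised Burkholderia cepacia lipase (on diatomite), vinyl acetate (4 equiv), dry t-BuOMe, 0 → 20 °C, chiral HPLC monitoring; filter off enzyme; cold chromatography on B(OH)3-impregnated SiO2
Reagents that add atoms: none
Why: The active-site serine of the lipase is acetylated by vinyl acetate, the departing vinyl alcohol tautomerises to acetaldehyde so the transfer is irreversible, and the acetyl-enzyme then delivers acetyl to the one primary hydroxyl of 9 that the chiral pocket places beside it, forming the O1–C(O)CH3 bond. The closest known reaction type is the lipase-catalysed desymmetrising acetylation of 2-O-substituted glycerols and other 2-substituted propane-1,3-diols with enol esters. No ring is closed. The single new stereocentre, glycerol C2, arises because the two CH2OH arms of the achiral diol become different, and it is under catalyst control: acetylation of the pro-S arm gives the (S) centre of the 1-O-acetyl-2-O-acyl-sn-glycerol. The step needs enantiotopic-group selectivity, which the enzyme pocket should supply with the bulky terpenoid ester at O2 as recognition element, and chemoselectivity for primary hydroxyl over the existing ester, which rests on the primary-position preference of the lipase and on the conjugated, β,β-disubstituted enoate at O2 being a poor acyl donor both for the enzyme and for O2→O3 migration in the dry neutral medium. Running slightly past full consumption of 9 should raise the enantiomeric purity, since the minor enantiomer still has the fast-reacting pro-S arm free and is drained into the achiral diacetate.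

**Compound list**
1 | dihydro-β-ionone, 4-(2,6,6-trimethylcyclohex-1-en-1-yl)butan-2-one | CC(=O)CCC1=C(C)CCCC1(C)C | starting material
2 | triethyl phosphonoacetate | CCOC(=O)CP(=O)(OCC)OCC | starting material
3 | sodium salt of triethyl phosphonoacetate (phosphonate carbanion) | CCOC(=O)[CH-]P(=O)(OCC)OCC.[Na+] | intermediate (not isolated)
4 | ethyl (2E)-3-methyl-5-(2,6,6-trimethylcyclohex-1-en-1-yl)pent-2-enoate | CCOC(=O)/C=C(\C)CCC1=C(C)CCCC1(C)C | intermediate
5 | (2E)-3-methyl-5-(2,6,6-trimethylcyclohex-1-en-1-yl)pent-2-enoic acid | OC(=O)/C=C(\C)CCC1=C(C)CCCC1(C)C | intermediate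
6 | cis-2-phenyl-1,3-dioxan-5-ol (cis-1,3-O-benzylideneglycerol) | O[C@H]1CO[C@@H](c2ccccc2)OC1 | starting material
7 | cis-2-phenyl-1,3-dioxan-5-yl (2E)-3-methyl-5-(2,6,6-trimethylcyclohex-1-en-1-yl)pent-2-enoate | O=C(O[C@H]1CO[C@@H](c2ccccc2)OC1)/C=C(\C)CCC1=C(C)CCCC1(C)C | intermediate
8 | 2-hydroxy-1,3,2-dioxaborinan-5-yl (2E)-3-methyl-5-(2,6,6-trimethylcyclohex-1-en-1-yl)pent-2-enoate (cyclic borate ester) | OB1OCC(CO1)OC(=O)/C=C(\C)CCC1=C(C)CCCC1(C)C | intermediate (not isolated)
9 | 1,3-dihydroxypropan-2-yl (2E)-3-methyl-5-(2,6,6-trimethylcyclohex-1-en-1-yl)pent-2-enoate (achiral 2-acylglycerol) | OCC(CO)OC(=O)/C=C(\C)CCC1=C(C)CCCC1(C)C | intermediate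
10 | vinyl acetate | CC(=O)OC=C | starting material
11 | (2S)-1-(acetyloxy)-3-hydroxypropan-2-yl (2E)-3-methyl-5-(2,6,6-trimethylcyclohex-1-en-1-yl)pent-2-enoate | CC(=O)OC[C@H](CO)OC(=O)/C=C(\C)CCC1=C(C)CCCC1(C)C | target

**Step count**
Total steps: 5. Longest linear sequence: 5 steps (1 → 4 → 5 → 7 → 9 → 11).

**Steps most likely to fail**

Step 5. The lipase may discriminate the two hydroxymethyl arms poorly or in the reverse sense, and slow O2→O3 acyl drift may compete if the run is sluggish. The fallback sets out from 9 and comes back at 11. Diol 9 is acetylated exhaustively (Ac2O, pyridine, cat. DMAP, CH2Cl2, 0 °C, fast enough to outrun migration) to the achiral 1,3-bis(acetyloxy)propan-2-yl (2E)-3-methyl-5-(2,6,6-trimethylcyclohex-1-en-1-yl)pent-2-enoate F1. One enantiotopic acetate is then removed by lipase-catalysed alcoholysis with n-BuOH in t-BuOMe, using the same lipase or another from the screen. A lipase attacks the same arm in acylation and in deacylation, so an enzyme that acetylates the pro-R arm of 9 should strip the pro-R acetate of F1 and leave the acetate on the pro-S arm, which is 11. The triacylglycerol-like F1 is also closer to the natural substrates of these enzymes.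

Step 4. The acyl group may migrate from O2 to a primary oxygen during the hot acetal cleavage or the work-up, or cleavage may be incomplete; either destroys the symmetry on which step 5 depends. The fallback sets out from 5 and comes back at 9. Commercial glycerol is silylated at both primary hydroxyls (TBSCl 2.05 equiv, imidazole, CH2Cl2, 0 °C) to 1,3-bis(tert-butyldimethylsilyloxy)propan-2-ol F2. F2 is esterified with 5 (DCC, DMAP, CH2Cl2) to 1,3-bis(tert-butyldimethylsilyloxy)propan-2-yl (2E)-3-methyl-5-(2,6,6-trimethylcyclohex-1-en-1-yl)pent-2-enoate F3. Desilylation with acidic fluoride (HF·pyridine, pyridine/THF, 0 °C), where no free alkoxide is formed, should release 9 at low temperature.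

Step 1. E/Z control in the olefination of an unsymmetrical methyl ketone may be weak and the separation of the geometric isomers laborious. The fallback sets out from 1 and comes back at 4. The kinetic methyl-side enolate of 1 (LiN(i-Pr)2, THF, −78 °C) is trapped with ClP(O)(OEt)2 to give diethyl 4-(2,6,6-trimethylcyclohex-1-en-1-yl)but-1-en-2-yl phosphate F4. Further LiN(i-Pr)2 eliminates F4 to the terminal alkyne 2-(but-3-yn-1-yl)-1,3,3-trimethylcyclohex-1-ene F5. Cp2ZrCl2-catalysed methylalumination (AlMe3, CH2Cl2, rt) adds methyl and aluminium syn across the triple bond to give dimethyl[(1E)-2-methyl-4-(2,6,6-trimethylcyclohex-1-en-1-yl)but-1-en-1-yl]alane F6. Quenching with ethyl chloroformate replaces aluminium by CO2Et with retention, so 4 should form as the (2E)-isomer by a stereospecific, kinetically controlled route.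

**Further compounds**
F1 | step 5 | 1,3-bis(acetyloxy)propan-2-yl (2E)-3-methyl-5-(2,6,6-trimethylcyclohex-1-en-1-yl)pent-2-enoate | CC(=O)OCC(COC(C)=O)OC(=O)/C=C(\C)CCC1=C(C)CCCC1(C)C
F2 | step 4 | 1,3-bis(tert-butyldimethylsilyloxy)propan-2-ol | CC(C)(C)[Si](C)(C)OCC(O)CO[Si](C)(C)C(C)(C)C
F3 | step 4 | 1,3-bis(tert-butyldimethylsilyloxy)propan-2-yl (2E)-3-methyl-5-(2,6,6-trimethylcyclohex-1-en-1-yl)pent-2-enoate | CC(C)(C)[Si](C)(C)OCC(CO[Si](C)(C)C(C)(C)C)OC(=O)/C=C(\C)CCC1=C(C)CCCC1(C)C
F4 | step 1 | diethyl 4-(2,6,6-trimethylcyclohex-1-en-1-yl)but-1-en-2-yl phosphate | C=C(CCC1=C(C)CCCC1(C)C)OP(=O)(OCC)OCC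
F5 | step 1 | 2-(but-3-yn-1-yl)-1,3,3-trimethylcyclohex-1-ene | C#CCCC1=C(C)CCCC1(C)C
F6 | step 1 | dimethyl[(1E)-2-methyl-4-(2,6,6-trimethylcyclohex-1-en-1-yl)but-1-en-1-yl]alane | C[Al](C)/C=C(\C)CCC1=C(C)CCCC1(C)C
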